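Time was the first thing I looked at in this flask: it runs 20 h, and I wanted to see what happens in the first minutes of that.

    crystals ⇌ target, rate k1*(cs1 - [target]) while solid is left; crystals form when [target] > cs1 (cs1 = 0.056 M, k1 = 3.08 h⁻¹)
    starting material + free catalyst ⇌ catalyst intermediate A (K2 = 23.8 M⁻¹, k2 = 27000 M⁻¹ h⁻¹)
    coupling partner → decomposed reagent (k3 = 0.970 h⁻¹)
    second substrate + free catalyst ⇌ catalyst intermediate B (K4 = 11 M⁻¹, k4 = 4550 M⁻¹ h⁻¹)
    coupling partner + catalyst intermediate B → free catalyst + second product (k5 = 1.35 × 10⁵ M⁻¹ h⁻¹)
    coupling partner + catalyst intermediate A → free catalyst + target (k6 = 37700 M⁻¹ h⁻¹)

starting material 0.061 M; second substrate 0.0610 M; coupling partner 0.0610 M; free catalyst 0.12 mM; time 20 h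

1. the state of affairs at 20 h: stopped, and by what, or still going (the coupling partner has run out first / forward and back rates have come level / no working catalyst is left / all of the starting material has reacted / it is still moving)
2. amount of target at 20 h, in percent of the starting material charged

- target is meant together with its crystals
- solid, in amounts per volume of the solution: crystals
- the reaction counts as stopped when no species that holds the starting material changes by six tenths of a point or more over the second half of the time
- run time (flask): 20 h

I reckoned in powers of ten. In the first instants free catalyst met both substrates, and by forward rates starting material took it up 5.9 times as fast as second substrate did. Each intermediate then had two ways: fall back, or go on with coupling partner.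

catalyst intermediate A: back 1130 h⁻¹, on 2300 h⁻¹
catalyst intermediate B: back 414 h⁻¹, on 8240 h⁻¹

The first of these stood 3.07 powers of ten above the decomposition of coupling partner, so I took the intermediates as steady. For each free catalyst, that put 0.480 in intermediate A and 0.0321 in intermediate B.

Coupling partner then fell by three pseudo-first-order paths, which I reckoned at the charged amounts:

to target 1.44 h⁻¹
to second product 0.344 h⁻¹
to decomposed reagent 0.970 h⁻¹

target path / sum of the paths = 52.2%

This opening share is the part of the coupling partner that becomes target at the charged amounts. Decomposition by itself takes coupling partner down 8.43 powers of ten in 20 h. Its charge equals that of starting material, and part of it goes elsewhere, so I expected it to be the limiting reagent.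

Towards the end, going on slows and the intermediates approach equilibrium. With the substrates still at their charge, the share sinks to 32.1%. My figure was the opening share times the charge ratio, 52.2%, and I took it as somewhat high because the share near the end was lower. That is 0.0318 M of target, below the solubility, so I expected no crystals.

The forecast said the coupling partner has run out first, with 47% of target (44% to 50%), the share falling “less as it runs low and the second-substrate route gains share”.

The simulation gave the same end, the coupling partner has run out first, with 47.3% of target, 4.9 percentage points under my figure. The couplings and the decomposition ran while coupling partner was there; at 2.00 h it stood at 0.00557% of its charge, and the step from starting material to catalyst intermediate A had >99.9% of its turnover behind it. Starting material stood at 52.6% then and at 52.6% after 200 h, with crystals at 0%.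

For the neighbour flask with 0.037 M of coupling partner, each free catalyst had 0.651 in intermediate A and 0.0513 in intermediate B, so I reckoned the opening share at 54.3% and the target at 32.9%. That neighbour flask gave 29.6%.

The numbers are invented.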